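**Strategy.** The flavone is disconnected at C4: carbon monoxide supplies the carbonyl carbon and is inserted between C4a of a ring A iodide and C3 of a ring B arylacetylene in one palladium-catalysed carbonylative Sonogashira coupling, which forms C4a–C4 and C4–C3 and gives an open-chain ynone. The step exploits the position of C4a between the oxygenated carbons C5 and C8a and para to C7: a threefold-symmetric phloroglucinol tris(MOM) ether is iodinated at its only kind of ring CH, and either flanking oxygen can later serve as O1. The precursors are 2-iodo-1,3,5-tris(methoxymethoxy)benzene, carbon monoxide and the 3-O-MOM-protected 2,4,5-trimethoxyphenylacetylene; amine addition and acid then close ring C.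

Key step: step 9

Remark: MOM = methoxymethyl. Enaminone 17 is drawn as its E isomer; its geometry is of no consequence, because both isomers close to the same pyranone. The target has no stereocentre. The precursor and product structures of the key step were checked against the target and needed no correction.

**Route**

Step 1
Reactants: 1 phloroglucinol
Product: 2 1,3,5-tris(methoxymethoxy)benzene
Conditions: NaH (3.6 equiv), MOMCl (3.6 equiv), DMF, 0 °C → rt
Reagents that add atoms: chloromethyl methyl ether (MOMCl), COCCl
Why: Williamson-type O-alkylation of the three phenoxides with the hard electrophile MOMCl should give the triether (methoxymethyl protection).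

Step 2
Reactants: 2 1,3,5-tris(methoxymethoxy)benzene
Product: 4 2-iodo-1,3,5-tris(methoxymethoxy)benzene, via aryllithium 3 (not isolated)
Conditions: n-BuLi, THF, 0 °C; then I2, −78 °C → rt
Reagents that add atoms: iodine, II
Why: Directed ortho-metalation removes a ring proton flanked by two chelating MOM ethers (all three ring CH are equivalent), and iodinolysis of the aryllithium should give the single possible iodide.

Step 3
Reactants: 5 1,2,4-trimethoxybenzene
Product: 7 2,3,6-trimethoxybenzaldehyde, via aryllithium 6 (not isolated)
Conditions: n-BuLi, TMEDA, THF, 0 °C → rt; then DMF, −78 °C → rt; H2O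
Reagents that add atoms: N,N-dimethylformamide, CN(C)C=O
Why: Directed ortho-metalation takes place at the CH flanked by two methoxy groups, and the aryllithium is formylated by DMF (Bouveault-type formylation).

Step 4
Reactants: 7 2,3,6-trimethoxybenzaldehyde
Product: 8 3-bromo-2,5,6-trimethoxybenzaldehyde
Conditions: NBS (1.05 equiv), MeCN, 0 °C → rt
Reagents that add atoms: N-bromosuccinimide, O=C1CCC(=O)N1Br
Why: Electrophilic aromatic bromination should go to the CH that is ortho to one methoxy group, para to another and meta to the formyl group, the other free CH being para to the deactivating aldehyde and activated by one methoxy group only.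

Step 5
Reactants: 8 3-bromo-2,5,6-trimethoxybenzaldehyde
Product: 10 3-bromo-2,5,6-trimethoxyphenol, via aryl formate 9 (not isolated)
Conditions: mCPBA, CH2Cl2, 0 °C → rt; aq. Na2S2O3/NaHCO3 wash; then K2CO3 (cat.), MeOH, rt
Reagents that add atoms: meta-chloroperbenzoic acid (mCPBA), O=C(OO)c1cccc(Cl)c1
Why: Baeyer–Villiger (Dakin-type) oxidation, in which the electron-rich aryl group flanked by two methoxy groups migrates in the Criegee adduct to give the aryl formate, which is cleaved by methanolysis.

Step 6
Reactants: 10 3-bromo-2,5,6-trimethoxyphenol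
Product: 11 1-bromo-2,4,5-trimethoxy-3-(methoxymethoxy)benzene
Conditions: NaH, MOMCl, DMF, 0 °C → rt
Reagents that add atoms: chloromethyl methyl ether (MOMCl), COCCl
Why: Williamson-type methoxymethylation of the hindered phenoxide, which masks the C3' oxygen with the same acid-labile group as ring A.

Step 7
Reactants: 11 1-bromo-2,4,5-trimethoxy-3-(methoxymethoxy)benzene; 12 trimethylsilylacetylene
Product: 13 trimethyl{[2,4,5-trimethoxy-3-(methoxymethoxy)phenyl]ethynyl}silane
Conditions: PdCl2(PhCN)2 (3 mol %), [HP(t-Bu)3]BF4 (6 mol %), CuI (2 mol %), i-Pr2NH, 1,4-dioxane, rt → 50 °C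
Reagents that add atoms: none
Why: Sonogashira coupling, in which the bulky electron-rich P(t-Bu)3 ligand lets zerovalent palladium insert into the electron-rich ortho-substituted C–Br bond and the silyl cap prevents double coupling.

Step 8
Reactants: 13 trimethyl{[2,4,5-trimethoxy-3-(methoxymethoxy)phenyl]ethynyl}silane
Product: 14 1-ethynyl-2,4,5-trimethoxy-3-(methoxymethoxy)benzene
Conditions: K2CO3 (cat.), MeOH, rt
Reagents that add atoms: none
Why: Base-catalysed methanolysis of the C(sp)–Si bond (protiodesilylation) should free the terminal alkyne without touching the acetal or the methyl ethers.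

Step 9
Reactants: 4 2-iodo-1,3,5-tris(methoxymethoxy)benzene; 14 1-ethynyl-2,4,5-trimethoxy-3-(methoxymethoxy)benzene; 15 carbon monoxide
Product: 16 1-[2,4,6-tris(methoxymethoxy)phenyl]-3-[2,4,5-trimethoxy-3-(methoxymethoxy)phenyl]prop-2-yn-1-one
Conditions: PdCl2(PPh3)2 (5 mol %), Et3N (3 equiv), THF, CO (10 bar), 50 °C
Reagents that add atoms: none
Why: Zerovalent palladium, generated in situ from PdCl2(PPh3)2, inserts into the C4a–I bond of 4, CO then inserts into the aryl–palladium bond to give an aroyl complex of divalent palladium, amine-assisted transfer of the alkynyl group of 14 follows, and reductive elimination delivers the ynone, so that C4a–C4 and C4–C3 are both made in this one operation. The closest known reaction type is the carbonylative Sonogashira coupling of aryl iodides with terminal alkynes, a standard three-component ynone synthesis. No ring is closed and no stereocentre is formed here; ring C is left for step 10. The selectivity required is CO insertion ahead of direct aryl–alkynyl coupling and of hydrodeiodination: the two ortho OMOM groups at C5 and C8a crowd the aryl–palladium centre against the alkynyl ligand yet admit the small CO, the electron-rich aryl group migrates readily onto CO, and 10 bar of CO without a copper co-catalyst should keep acylation faster than alkynylation. Because ring A is threefold symmetric, 4 is the only possible iodide and no regiochemical question arises at C4a.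

Step 10
Reactants: 16 1-[2,4,6-tris(methoxymethoxy)phenyl]-3-[2,4,5-trimethoxy-3-(methoxymethoxy)phenyl]prop-2-yn-1-one
Product: 18 5,7,3'-trihydroxy-2',4',5'-trimethoxyflavone, via enaminone 17 (not isolated)
Conditions: Et2NH, EtOH, rt; evaporate; then HCl (3 M in MeOH), 60 °C
Reagents that add atoms: none
Why: Conjugate (aza-Michael) addition of Et2NH turns the ynone into a β-enaminone whose only electrophilic carbon is C2, so that after acid-catalysed cleavage of the four MOM acetals one of the two equivalent ortho hydroxyls of ring A displaces the amine by addition–elimination and closes ring C in the six-membered (6-endo) sense only, the aurone-forming 5-exo path being excluded.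

**Compound list**

1 | phloroglucinol | Oc1cc(O)cc(O)c1 | starting material
2 | 1,3,5-tris(methoxymethoxy)benzene | COCOc1cc(OCOC)cc(OCOC)c1 | intermediate
3 | [2,4,6-tris(methoxymethoxy)phenyl]lithium | [Li]c1c(OCOC)cc(OCOC)cc1OCOC | intermediate
4 | 2-iodo-1,3,5-tris(methoxymethoxy)benzene | COCOc1cc(OCOC)c(I)c(OCOC)c1 | intermediate
5 | 1,2,4-trimethoxybenzene | COc1ccc(OC)c(OC)c1 | starting material
6 | (2,3,6-trimethoxyphenyl)lithium | [Li]c1c(OC)ccc(OC)c1OC | intermediate
7 | 2,3,6-trimethoxybenzaldehyde | COc1ccc(OC)c(C=O)c1OC | intermediate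
8 | 3-bromo-2,5,6-trimethoxybenzaldehyde | COc1cc(Br)c(OC)c(C=O)c1OC | intermediate
9 | 3-bromo-2,5,6-trimethoxyphenyl formate | COc1cc(Br)c(OC)c(OC=O)c1OC | intermediate
10 | 3-bromo-2,5,6-trimethoxyphenol | COc1cc(Br)c(OC)c(O)c1OC | intermediate
11 | 1-bromo-2,4,5-trimethoxy-3-(methoxymethoxy)benzene | COCOc1c(OC)c(Br)cc(OC)c1OC | intermediate
12 | trimethylsilylacetylene | C#C[Si](C)(C)C | starting material
13 | trimethyl{[2,4,5-trimethoxy-3-(methoxymethoxy)phenyl]ethynyl}silane | COCOc1c(OC)c(C#C[Si](C)(C)C)cc(OC)c1OC | intermediate
14 | 1-ethynyl-2,4,5-trimethoxy-3-(methoxymethoxy)benzene | C#Cc1cc(OC)c(OC)c(OCOC)c1OC | intermediate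
15 | carbon monoxide | [C-]#[O+] | starting material
16 | 1-[2,4,6-tris(methoxymethoxy)phenyl]-3-[2,4,5-trimethoxy-3-(methoxymethoxy)phenyl]prop-2-yn-1-one | O=C(C#Cc1cc(OC)c(OC)c(OCOC)c1OC)c1c(OCOC)cc(OCOC)cc1OCOC | intermediate
17 | (E)-3-(diethylamino)-1-[2,4,6-tris(methoxymethoxy)phenyl]-3-[2,4,5-trimethoxy-3-(methoxymethoxy)phenyl]prop-2-en-1-one | CCN(CC)/C(=C/C(=O)c1c(OCOC)cc(OCOC)cc1OCOC)c1cc(OC)c(OC)c(OCOC)c1OC | intermediate
18 | 5,7,3'-trihydroxy-2',4',5'-trimethoxyflavone | COc1cc(-c2cc(=O)c3c(O)cc(O)cc3o2)c(OC)c(O)c1OC | target

**Step count and risks**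

Total steps: 10 (ring A: steps 1–2; ring B: steps 3–8; union and closure: steps 9–10).
Longest linear sequence: 8 steps (5 → 7 → 8 → 10 → 11 → 13 → 14 → 16 → 18).

Steps most likely to fail:

1. Step 9 (key step). The crowded, electron-rich aryl–palladium intermediate may take up CO too slowly, so that direct alkynylation, hydrodeiodination or catalyst decay competes with acyl transfer. The fallback sets out from 2 and 14 and returns at 16. Aryllithium 3, made from 2 as in step 2, is quenched with DMF to give 2,4,6-tris(methoxymethoxy)benzaldehyde F1. The lithium acetylide of 14 (n-BuLi, THF, −78 °C) is added to F1 to give racemic 1-[2,4,6-tris(methoxymethoxy)phenyl]-3-[2,4,5-trimethoxy-3-(methoxymethoxy)phenyl]prop-2-yn-1-ol F2. Oxidation of this propargylic benzylic alcohol with MnO2 in CH2Cl2 should give 16, so that C4 comes from DMF and not from CO.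

2. Step 7. Oxidative addition into the electron-rich bromide flanked by an ortho methoxy group may be slow, letting oligomerisation or oxidative dimerisation of 12 outrun the cross-coupling. The fallback sets out from 11 and returns at 14, bypassing 13. Bromine–lithium exchange (n-BuLi, THF, −78 °C) and a DMF quench give 2,4,5-trimethoxy-3-(methoxymethoxy)benzaldehyde F3. One-carbon homologation with dimethyl (1-diazo-2-oxopropyl)phosphonate, K2CO3 and MeOH (Ohira–Bestmann reaction) should give 14 directly.

3. Step 4. Regiocontrol of the bromination may be incomplete (attack para to the formyl group) or a second bromine may enter. The fallback sets out from 5 and returns at 14; it puts the alkyne carbon on first and the C3' oxygen on afterwards by metalation.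
   - Iodination of 5 with NIS (MeCN, cat. TFA) goes to the single most activated position and gives 1-iodo-2,4,5-trimethoxybenzene F4.
   - Sonogashira coupling with (triisopropylsilyl)acetylene (PdCl2(PPh3)2, CuI, Et3N) gives triisopropyl[(2,4,5-trimethoxyphenyl)ethynyl]silane F5.
   - Directed lithiation between the two methoxy groups (n-BuLi, TMEDA, THF), B(OMe)3 and then H2O2/AcOH give 2,5,6-trimethoxy-3-[(triisopropylsilyl)ethynyl]phenol F6.
   - MOMCl/NaH gives triisopropyl{[2,4,5-trimethoxy-3-(methoxymethoxy)phenyl]ethynyl}silane F7.
   - TBAF in THF should then give 14.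

**Further compounds**

F1 | step 9 | 2,4,6-tris(methoxymethoxy)benzaldehyde | O=Cc1c(OCOC)cc(OCOC)cc1OCOC
F2 | step 9 | 1-[2,4,6-tris(methoxymethoxy)phenyl]-3-[2,4,5-trimethoxy-3-(methoxymethoxy)phenyl]prop-2-yn-1-ol (racemic) | OC(C#Cc1cc(OC)c(OC)c(OCOC)c1OC)c1c(OCOC)cc(OCOC)cc1OCOC
F3 | step 7 | 2,4,5-trimethoxy-3-(methoxymethoxy)benzaldehyde | COCOc1c(OC)c(C=O)cc(OC)c1OC
F4 | step 4 | 1-iodo-2,4,5-trimethoxybenzene | COc1cc(OC)c(OC)cc1I
F5 | step 4 | triisopropyl[(2,4,5-trimethoxyphenyl)ethynyl]silane | COc1cc(OC)c(OC)cc1C#C[Si](C(C)C)(C(C)C)C(C)C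
F6 | step 4 | 2,5,6-trimethoxy-3-[(triisopropylsilyl)ethynyl]phenol | COc1cc(C#C[Si](C(C)C)(C(C)C)C(C)C)c(OC)c(O)c1OC
F7 | step 4 | triisopropyl{[2,4,5-trimethoxy-3-(methoxymethoxy)phenyl]ethynyl}silane | COCOc1c(OC)c(C#C[Si](C(C)C)(C(C)C)C(C)C)cc(OC)c1OC
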